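The earlier runs and the new flask were generated by integration with made-up constants; noise was put on by code.

The ratio of intermediate to starting material in the eta run stood at 0.459 after 40.0 s and 0.458 after 60.0 s, while target went on growing. So I took the two as one pool with a steady split (a pre-equilibrium), and target as what leaves that pool.

| setting | alpha | eta | dawn | winter | summer |
|---|---|---|---|---|---|
| starting material | 0.80 M | 0.80 M | 0.80 M | 0.80 M | 0.80 M |
| coupling partner | 1.5 equiv | 1.5 equiv | 1.50 equiv | 1.50 equiv | 1.50 equiv |
| free catalyst | 7.1 mol% | 23 mol% | 5 mol% | 10 mol% | 20 mol% |
| second catalyst | 1 mol% | 1 mol% | 1 mol% | 1 mol% | 1 mol% |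
| remark | run made earlier | run made earlier |  |  |  |
| time |  |  | 2.0 min | 2.0 min | 2.0 min |

| run | time / s | intermediate / % | starting material / % | target / % |
|---|---|---|---|---|
| alpha | 15.0 | 14.5 | 84.2 | 0 |
| alpha | 30.0 | 23.8 | 75.3 | 1.4 |
| alpha | 50.0 | 25.8 | 69.3 | 3.3 |
| alpha | 60.0 | 27.7 | 67.6 | 5.4 |
| eta | 10.0 | 24.7 | 74.9 | 0.2 |
| eta | 20.0 | 29.5 | 69.0 | 1.3 |
| eta | 40.0 | 30.3 | 66.0 | 5.1 |
| eta | 60.0 | 29.4 | 64.2 | 6.9 |

(readings scatter by 0.5 percentage points)



1. which of these there is most of at the end, counted by the starting material in it, dawn (intermediate / starting material / target)
2. which of these there is most of at the end, counted by the starting material in it, winter (intermediate / starting material / target)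
3. which of these there is most of at the end, counted by the starting material in it, summer (intermediate / starting material / target)
4. the largest of these amounts at the end, in percent of the starting material charged, dawn
5. the largest of these amounts at the end, in percent of the starting material charged, winter
6. the largest of these amounts at the end, in percent of the starting material charged, summer

From the last eta reading I got 68.6%: this is the pool share, the fraction of starting material plus intermediate that stands as starting material. At that split starting material stays ahead of intermediate, and its fraction of the charge is the pool share times what target has not taken.

Does dawn, with less free catalyst than winter or summer, reach the split? Its loading times its time is 1.41 times that of the alpha run at its last reading, where the ratio had already come to 0.410. So I expected dawn to end near the split.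

Can target overtake starting material? That needs a target fraction of 40.7%. The eta pace between 20.0 s and 40.0 s, held for 2.0 min, gives 22.8%, which is less. So I expected starting material to be largest in dawn, winter and summer. For summer, whose loading is close to eta's, I scaled the last eta target to 2.0 min, which gave 13.8% target and so 59.1% starting material.

The forecast gave 62%, 60% and 59% for dawn, winter and summer, in its words: “Starting material remains largest in all three.”

Starting material came out largest at 63.3% in dawn, 60.4% in winter and 59.2% in summer.

    starting material + free catalyst ⇌ free catalyst + intermediate (K = 0.480, k = 0.260 M⁻¹ s⁻¹)
    coupling partner + second catalyst + intermediate → second catalyst + target (k = 0.500 M⁻² s⁻¹)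
    second catalyst → spent catalyst (k = 0.00180 s⁻¹)
    coupling partner ⇌ dormant form (K = 0.940, k = 5.30 × 10⁻⁴ s⁻¹)

In summer the relaxation half-life of the first step alone, both ways together, was 0.0901 min at 2.00 min, short against the 2.0 min of the run. The pool share applied to summer's 13.2% of target gives 59.5% starting material.

The neighbour, summer made with 0.48 M of starting material and the same equivalents and loadings, ended with 4.89% target. The pool share turns that into 65.2% starting material, and the computed flask holds 64.6%.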